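(The numbers are invented; no experiment stands behind them.)

Ask of zeta and of epsilon how much single product stands at the end, and whether triple product has passed it.

    starting material + partner → single product + by-product (k1 = 2.33 /M/s)
    partner + single product → double product + by-product (k2 = 0.753 /M/s)
    partner + double product → triple product + by-product (k3 = 2.64 /M/s)
    single product ⇌ isomer of the product (K4 = 7.64, k4 = 0.00297 /s)
    partner → decomposed reagent (k5 = 0.0296 /s)
    2 starting material → self-condensation product (k6 = 1.68 /M/s)

| setting | zeta | epsilon |
|---|---|---|
| starting material | 16 mM | 16 mM |
| partner | 32.0 mM | 80.0 mM |
| time | 3.0 min | 3.0 min |

- which of the two there is more of at the end, zeta (triple product / single product)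
- which of the two there is more of at the end, epsilon (triple product / single product)
- how much single product is there at the end, in percent of the starting material charged: zeta
- how much single product is there at the end, in percent of the starting material charged: epsilon

Draw the single-product curve from its start. It rises at 1.19 mM/s in zeta and 2.98 mM/s in epsilon, while step 1 takes starting material 1.39 times as fast as self-condensation in zeta and 3.47 times as fast in epsilon. Carry these starting shares forward as a rough guess, so that 58.1% of the charge enters the single-product line in zeta and 77.6% in epsilon.

Put the knee near 0.563 min, the lifetime of partner under its decay by step 5. Grant single product half the dose of partner that this decay allows, again a guess, and 66.6% of the line in zeta and 36.1% in epsilon stays in the pool of single product and isomer.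

Past the knee, use the relaxation time of that pair, the reciprocal of the forward constant times one plus the inverse equilibrium constant, 4.96 min, which is far longer than that lifetime under step 5. The curve sinks along it toward a level of 11.6% of the pool. Counting from zero, reckon single product at 59.9% of the pool at 3.0 min, so commit to 23.2% in zeta and 16.8% in epsilon.

The guess passes 19.4% beyond the pool in zeta, which is less than the single product reckoned there, so expect single product ahead in zeta. In epsilon 49.6% passes, and triple product needs a third of it to lead; step 3 has the larger constant, so expect triple product ahead.

The forecast gives single product for zeta and triple product for epsilon, with 25% and 18% of single product, both above my figures, and holds for epsilon that “much of the single product goes on to double, then quickly to triple”.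

The simulation gives 25.7% in zeta, where single product leads triple product's 7.07%, and 19.3% in epsilon, where triple product stands at 41.2%. Zeta at 1.50 min held 33.1% single product, 9.15% isomer and 1.90% of its partner; relaxing that pair for the remaining time gives 25.7%.

Now leave epsilon until 8.0 min: relaxing its 19.3% single product and 14.6% isomer from 3.0 min gives 9.54% of single product, and the computed flask holds 9.51% of it.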